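At late times a run's readings stop moving, so we replace each curve by its mean over the last readings and ask what that mean balances.

| setting | birch | alder | larch | flask |
|---|---|---|---|---|
| substrate | 0.086 M | 0.086 M | 0.13 M | 0.086 M |
| partner | 0.50 equiv | 0.75 equiv | 1 equiv | 1.00 equiv |
| remark | run made earlier | run made earlier | run made earlier |  |
| time |  |  |  | 1.0 h |

| run | time / min | target / % | over-reaction product / % | substrate / % |
|---|---|---|---|---|
| birch | 4.00 | 17.4 | 14.3 | 3.4 |
| birch | 6.00 | 17.1 | 16.6 | 0.9 |
| birch | 8.00 | 16.1 | 17.8 | 1.1 |
| birch | 15.0 | 15.3 | 16.8 | 0.3 |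
| birch | 20.0 | 14.4 | 18.1 | 0.2 |
| birch | 30.0 | 14.3 | 17.0 | 0.4 |
| birch | 50.0 | 15.2 | 15.8 | 0 |
| alder | 6.00 | 15.1 | 29.0 | 1.2 |
| alder | 15.0 | 13.0 | 31.1 | 0.8 |
| alder | 20.0 | 12.7 | 30.0 | 0 |
| alder | 30.0 | 13.7 | 31.7 | 0 |
| alder | 40.0 | 11.8 | 30.9 | 0.8 |
| alder | 50.0 | 12.3 | 31.1 | 0 |
| larch | 4.00 | 10.4 | 41.7 | 0 |
| larch | 12.0 | 6.3 | 46.3 | 0.5 |
| larch | 20.0 | 5.5 | 46.8 | 0.6 |
| larch | 30.0 | 5.7 | 47.0 | 0.2 |
| larch | 50.0 | 6.1 | 46.6 | 0.2 |

(each reading ± 0.5 percentage points)

1. the target standing at 1.0 h, as a percentage of the substrate charged
2. the over-reaction product standing at 1.0 h, as a percentage of the substrate charged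
3. amount of target if the flask were left three thousand times as long, in percent of the substrate charged



In larch from 20.0 min on, the mean target is 5.77% and the mean over-reaction product 46.8%. Our partner ledger, target plus twice the over-reaction product in percent of the substrate charged, comes to 99.4% against a charge of 1 equiv, which reads as two partner in each over-reaction product, with partner as limiting reagent.

Time first: by hand, a ledger that closes leaves no partner to take target. Larch falls short by 0.60 percentage points, and its target goes from 5.5% to 6.1% between 20.0 min and 50.0 min, against a scatter of 0.5 points, so we read the flask at 1.0 h and long after as a plateau.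

Concentration next: by hand, at equal equivalents, steps that each join two molecules change the clock and keep the split, so we assume that larch's captured share, target plus over-reaction product, 52.6%, holds from c(substrate) 0.13 M down to the flask's 0.086 M.

Partner last: the captured share at the last reading is 31.0% in birch and 43.4% in alder, so it moves with the charge, and we carry it only between larch and the flask, which have the same charge of 1.00 equiv. At that charge, with the ledger closed, over-reaction product is the charge minus the share, and target is twice the share minus the charge. For the flask we reckon 47.4% over-reaction product and 5.13% target.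

The forecast gives 5.2% target, 47.5% over-reaction product and 5% after the long wait, on the ground that “Everything stops once the partner is spent”.

The flask gives 5.49% target, 47.3% over-reaction product and 5.48% after the long wait, and its ledger reads >99.9%.

    substrate + partner → target + by-product (k = 0.620 M⁻¹ s⁻¹)
    2 substrate → homo dimer (k = 0.480 M⁻¹ s⁻¹)
    partner + target → over-reaction product (k = 0.360 M⁻¹ s⁻¹)

In the flask at 1.00 h, 0.0092% of the partner remains, and the half-life of target by partner + target is 68 h, far longer than the 1.0 h of the reading. Target still stands at 5.48% at 10.0 h. A further flask with 0.250 equiv of partner, 0% of it left, holds 12.3% target and 6.36% over-reaction product, a ledger of 25.0%.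

The earlier runs and the new flask are calculated from invented constants, and the scatter is random.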